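**Conventions.** Target numbering is used for every compound, including the bicyclic ones: ring A = C1–C5 and C10; ring B = C5–C10; side chain C11–C16 on C9; C17 on C8; C18 (methyl) and C19 (oxidised carbon) on C4; C20 on C10. β is the face of the decalin that carries C20, α the opposite face.

## Analysis of the target

Target 34 is a cis-fused decalin with a 3-methylenepent-4-enyl chain on C9, a tertiary carbinol at C8, a quaternary C4 (methyl C18 and acyloxymethyl C19) and an angular methyl group on C10. C19 is esterified with (Z)-4-hydroxycinnamic acid. The five stereocentres C4, C5, C10, C9 and C8 form an unbroken chain. H-5, C20, C18, C17 and C11 lie on the β face; C19 and the C8 hydroxyl lie on the α face. Every carbon substituent of the ring system except C19 therefore sits on the convex face of the cis-decalin. The sensitive groups are the Z-cinnamate (light, base and nucleophiles lead to the E isomer), the free phenol, the 2-substituted 1,3-diene (acid, heat, dienophiles) and the tertiary alcohol, which can eliminate or close an ether onto an electrophilic C12 or C13. The synthesis is hard because the cis fusion joins a quaternary C10 to a C5 that is flanked by the quaternary C4, because C9 lies between two fully substituted carbons, and because one enantiomer is required. The strategy rests on the six consecutive carbons C3–C4–C5–C10–C9–C8. With oxygen at C8 and carbon substituents at C10 and C4 they have the pattern of a guaiacol ring in which C3 and C8 are still bonded. Breaking that bond while C5 is joined to a two-carbon unit hanging on C8 makes ring B, and the fusion can then only be cis.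

## Retrosynthetic reasoning

**Cinnamate.** Target 34 is cut at the aryl–alkenyl bond to iodoacrylate 32 and boronic acid 33, and 32 at the acyl–oxygen bond to diol 30 and acid 31. The Z double bond is bought in 31 and the arene is attached last, so no protecting group has to be removed once the Z-cinnamate exists. Only the primary C19 hydroxyl of 30 can be acylated, so the tertiary alcohol needs no protection here.

**Diene.** Diol 30 comes from silyl ether 29 and this from ester 28 by reduction at C19. The diene of 28 is cut at C13–C14 to enol triflate 26 and stannane 27, and 26 goes back to methyl ketone 24. A methyl ketone gives the terminal enolate cleanly, and the coupling is neutral, so the diene appears only after every reduction that could touch it except the hydride reduction of the ester.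

**C9–C11.** Ketone 24 is cut between C9 and C11 to a C9 radical and enone 23. C9 is flanked by C8 and C10, both fully substituted, so ionic substitution is out, whereas a radical adds readily to an unhindered acceptor. The α face of C9 is the concave face of the cis-decalin. Hydrogen delivery to an sp2 C9 (hydroboration or hydrogenation of an exocyclic alkene) would therefore put C11 on the wrong side, while carbon delivery from the open β face puts it where the target has it. The radical precursor 22 comes from alcohol 21, ketone 20 and α-ketol 19, that is, from the C9 ketal of 18. The silyl group on the C8 oxygen of 20 keeps that oxygen out of the thioacylation and out of hemiketal formation with C13.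

**C4.** Ester 18 comes from alkene 17, which is cut at C4–C18 and traced to sulfone 15 through dienolate 16. The sulfonyl group at C2 is allylic to the enoate, so a two-electron reduction expels it and leaves the ester enolate exactly at C4. The α face of C4 is covered by ring B, so a methyl electrophile enters from β.

**C8–C17.** Carbinol 15 comes from ketone 14 and a methyl nucleophile. This is done before the reduction, which a ketone would not survive.

**Key disconnection.** Ketone 14 is cut at C5–C6 and C3–C8 is reconnected, which leads to the vinyl carbinol 11. The forward [3,3] shift of its alkoxide 12 makes ring B, fixes H-5 cis to C20, and leaves oxygen at C8 and the ketal at C9.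

**Vinyl carbinol.** Carbinol 11 is cut at C7–C8 to ketone 9 and vinylmagnesium bromide 10. The addition must come from the side of the C4=C5 bridge.

**Cycloadduct.** Ketone 9 is one enantiomer of racemate 8, which is cut at C1–C10 and C2–C3 to dienone ketal 7 and sulfone 6. Ketal 7 is the dearomatised form of guaiacol 5. The arene supplies C3, C4, C5, C10, C9 and C8 with C19 and C20 in place.

**Arene.** Guaiacol 5 is traced through bromides 3 and 2 to the commercial phenol 1 by ortho-bromination, O-methylation and exchange of bromine for hydroxyl.

## Alternatives that were turned down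

**Alternative 1: enamine Michael desymmetrisation.** The C4–C5 bond is cut. The precursor is the prochiral cyclohexadienone A1, which carries the racemic C19 aldehyde on a three-carbon tether. In the forward step a chiral primary amine forms the enamine at C4, which adds to C5 of one of the two enone arms and closes ring A to give the cis-fused enone aldehyde A2.
- For it: C4, C5 and C10 are set together by a catalyst, no resolution is needed, and the C4 quaternary centre needs no later alkylation. On absolute stereocontrol and on C4 it is stronger than the chosen route.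
- Against it: the enamine of an α-branched aldehyde is tetrasubstituted and slow to form, and its geometry decides the configuration at C4. The new bond joins a quaternary carbon to a carbon next to another quaternary carbon.
- Against it for ring B: A2 has its oxygen at C7 and a C8=C9 double bond. The target needs oxygen at C8, a methyl group on C8 and the chain on C9, so a carbonyl transposition and several redox steps would follow.
- Comparison: the chosen strategy pays with a resolution but delivers oxygen at C8 and a handle at C9 directly.

**Alternative 2: triene Diels–Alder.** The C5–C10 and C3–C4 bonds are cut, which leads to the open-chain triene A3 with a Z-enoate (C4=C5), a diene C10=C1–C2=C3, and a C6–C9 tether that already carries the C9 stereocentre and the C8 dioxolane. Heating would give the octalin ester A4.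
- For it: it is convergent, sets C4, C5 and C10 relative to C9 in one step, and has the C9 side-chain handle in place from the start. On C9 it is stronger than the chosen route, which sets C9 late.
- Against it: both new bonds end at carbons that become quaternary. The diene terminus C10 carries a methyl group on the inside, which disfavours the s-cis conformer and invites a 1,5-hydrogen shift at the temperatures required.
- Against it: the cis fusion is only one of the possible outcomes of a decatriene cycloaddition and depends on the single C9 stereocentre. A3, with two defined alkene geometries and an enantiopure C9, needs a long synthesis of its own.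
- Comparison: in the chosen strategy the cis fusion is a geometric necessity of the cage.

**Alternative 3: quinone Diels–Alder.** The C1–C10 and C4–C5 bonds are cut, which leads to quinone A5 (future ring B) and dienyl silyl ether A6. Under a chiral oxazaborolidinium Lewis acid they would give the cis-fused enedione A7.
- For it: catalytic enantiocontrol, C4 made with both substituents in place, C17 already present, and very few steps to the bicycle. On these points it is stronger than the chosen route.
- Against it: A6 carries a methyl group on the inside of the reacting terminus, so its s-cis conformer is strongly disfavoured, and the dienophile double bond is trisubstituted.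
- Against it: A7 has oxygen at C6 and C9 and a C7=C8 double bond. C6 must be deoxygenated, C8 hydrated with control, and two ketones told apart.
- Comparison: the chosen strategy uses a highly reactive diene (dienone ketal 7) and places oxygen only at C8 and C9.

Key step: step 7

## Remarks on the chemistry (assumptions)

- C2 of 14 and 15 carries an acidic hydrogen. Its configuration, and any partial shift of the double bond to C2=C3, is without consequence because all such forms give dienolate 16 in step 9. The compounds are drawn with the C2 configuration of 9.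
- The configuration at C9 of 21 and 22 is drawn as 9α-oxygen (hydride from the β face). It is lost in step 15.

## Route

Step 1
Reactants: 1 methyl 4-hydroxy-3-methylbenzoate
Product: 2 methyl 3-bromo-4-hydroxy-5-methylbenzoate
Conditions: Br2, AcOH, rt
Reagents that add atoms: bromine, BrBr
Why: Electrophilic aromatic bromination; the hydroxyl group directs to its only free ortho position, the para position being occupied by the ester.

Step 2
Reactants: 2 methyl 3-bromo-4-hydroxy-5-methylbenzoate
Product: 3 methyl 3-bromo-4-methoxy-5-methylbenzoate
Conditions: MeI, K2CO3, DMF, rt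
Reagents that add atoms: iodomethane, CI
Why: Williamson ether synthesis; the phenoxide is the only nucleophile present.

Step 3
Reactants: 3 methyl 3-bromo-4-methoxy-5-methylbenzoate
Product: 5 methyl 3-hydroxy-4-methoxy-5-methylbenzoate, via pinacol boronate 4 (not isolated)
Conditions: B2pin2, PdCl2(dppf) (cat.), KOAc, 1,4-dioxane, 90 °C; then 30% H2O2, aq. NaOH, THF, 0 °C
Reagents that add atoms: bis(pinacolato)diboron, CC1(C)OB(OC1(C)C)B1OC(C)(C)C(C)(C)O1 (boron and pinacol of 4); hydrogen peroxide, OO (oxygen of 5)
Why: Miyaura borylation of the aryl bromide followed by oxidation of the C–B bond puts the free hydroxyl next to the methoxy group without exposing the methyl ester to hot hydroxide.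

Step 4
Reactants: 5 methyl 3-hydroxy-4-methoxy-5-methylbenzoate; 6 phenyl vinyl sulfone
Product: 8 racemic bicyclo[2.2.2]octenone cycloadduct (C8 ketone; C9 dimethyl ketal; C10 bridgehead methyl; CO2Me on C4 of the C4=C5 bridge; phenylsulfonyl on C2 syn to that bridge), via dienone ketal 7 (not isolated)
Conditions: PhI(OAc)2, MeOH, 6 (excess), 0 °C → 50 °C
Reagents that add atoms: methanol, CO
Why: Oxidative dearomatisation of the guaiacol by PhI(OAc)2 in methanol gives the 6,6-dimethoxycyclohexa-2,4-dienone 7, whose methyl group on C10 slows self-dimerisation, and 7 is trapped by 6 in a Diels–Alder reaction. The sulfonyl-bearing carbon bonds to C3, the diene terminus next to the carbonyl group, and the CH2 group to the methyl-bearing C10, as is general for such dienones; the endo rule places the sulfonyl group syn to the new C4=C5 bridge, and the product is racemic.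

Step 5
Reactants: 8 racemic bicyclo[2.2.2]octenone cycloadduct
Product: 9 bicyclo[2.2.2]octenone cycloadduct as the single enantiomer in which the bridges C4=C5; C8–C9; C2–C1 follow clockwise when viewed from C3 towards C10
Conditions: preparative supercritical-fluid chromatography, amylose tris(3,5-dimethylphenylcarbamate) phase, CO2/MeOH
Reagents that add atoms: none
Why: Chromatographic resolution on a chiral stationary phase separates the enantiomers of the neutral, UV-active ketone; the absolute configuration of the retained enantiomer would be secured by X-ray diffraction using the anomalous scattering of sulfur.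

Step 6
Reactants: 9 bicyclo[2.2.2]octenone cycloadduct (single enantiomer); 10 vinylmagnesium bromide
Product: 11 vinyl carbinol (2-vinylbicyclo[2.2.2]oct-5-en-2-ol; vinyl on C8 syn to the C4=C5 bridge; hydroxyl syn to the C1–C2 bridge)
Conditions: CeCl3, THF, −78 °C
Reagents that add atoms: none
Why: 1,2-Addition of the weakly basic vinylcerium reagent to the ketone; the nucleophile approaches C8 past the sp2 bridge, which is less encumbered than the C1–C2 bridge, so the vinyl group ends up syn to the alkene as the rearrangement requires. The enoate and the α-sulfonyl C–H are left alone at −78 °C.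

Step 7
Reactants: 11 vinyl carbinol
Product: 14 keto ketal (cis-fused decalin; C8 ketone; C9 dimethyl ketal; C3=C4 enoate; 2β-phenylsulfonyl; 5β-H; 10β-CH3), via potassium alkoxide 12 (not isolated), via potassium enolate 13 (not isolated)
Conditions: KH, 18-crown-6, THF, 0 °C → rt; aq. NH4Cl
Reagents that add atoms: none
Why: Deprotonation gives alkoxide 12, in which the oxyanion weakens the adjacent C3–C8 bond, and a [3,3] sigmatropic shift through the 1,5-diene C6=C7–C8–C3–C4=C5 forms C5–C6 and breaks C3–C8. The closest known reaction type is the anionic oxy-Cope rearrangement of 2-vinylbicyclo[2.2.2]oct-5-en-2-ols from dienone-ketal cycloadducts, which gives cis-decalins. Ring B (C5–C6–C7–C8–C9–C10) is closed by the sigmatropic bond formation itself, the vinyl unit bridging C8 and C5 through the boat transition state that the bicycle enforces. The new stereocentre C5 is controlled by the cage: C6 can reach C5 only on the face turned towards the C8–C9 bridge, so H-5 ends up cis to the C10 methyl group, while C10 keeps its configuration from 9. The step needs the vinyl group syn to the C4=C5 bridge, which step 6 supplies, and it needs O–H rather than the α-sulfonyl C–H to be deprotonated, which the much greater kinetic acidity of the hydroxyl secures. The ester on C4 sits at the centre of the allyl fragment that takes up negative charge and should speed the shift without opening a conjugate-addition path. Enolate 13 is quenched by the more acidic C2–H and then by NH4Cl to give ketone 14, with oxygen at C8 and the ketal at C9.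

Step 8
Reactants: 14 keto ketal
Product: 15 carbinol (as 14 but C8 carries 8β-CH3 and 8α-OH)
Conditions: MeLi, CeCl3, THF, −78 °C
Reagents that add atoms: methyllithium, [Li]C
Why: Organocerium 1,2-addition, chosen because methylcerium reagents add to hindered ketones without acting as bases towards C2–H and without attacking the enoate. Allylic strain between the C4 ester and C5 keeps C6 axial on ring A and hence C1 axial on ring B, so the α face of C8 is blocked and the methyl group should enter equatorially from the β face.

Step 9
Reactants: 15 carbinol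
Product: 17 methyl ester (cis-decalin; C2=C3; 4β-CH3; 4α-CO2Me; 5β-H; 8α-OH; 8β-CH3; C9 dimethyl ketal; 10β-CH3), via lithium dienolate 16 (not isolated)
Conditions: Li, NH3(l)/THF, −78 °C (15 added to the blue solution); isoprene; MeI, −78 → −33 °C
Reagents that add atoms: iodomethane, CI
Why: Two-electron dissolving-metal reduction cleaves the allylic C2–S bond of the γ-sulfonyl enoate and leaves the extended ester enolate 16 (reductive desulfonylation), which is C-methylated at its α-carbon C4 as lithium dienolates are. The α face of C4 is the concave face of the cis-decalin, covered by C6 in one half-chair of ring A and by C9 in the other, so the methyl group should enter from β and C19 stays α. Sulfur leaves as sulfinate and the double bond is left at C2=C3.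

Step 10
Reactants: 17 methyl ester
Product: 18 saturated ester (as 17 with a C2–C3 single bond)
Conditions: H2 (1 atm), Pd/C, EtOAc, rt
Reagents that add atoms: none
Why: Heterogeneous hydrogenation of the only C=C bond; no stereocentre is formed because C2 and C3 become methylene groups, and the ketal is stable in the neutral medium.

Step 11
Reactants: 18 saturated ester
Product: 19 α-ketol (as 18 with a C9 ketone)
Conditions: 2 M HCl, THF, rt
Reagents that add atoms: water, O
Why: Acid hydrolysis of the dimethyl ketal, helped by relief of crowding at C9; the tertiary alcohol next to the developing carbonyl group does not ionise and the neopentyl ester is not hydrolysed.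

Step 12
Reactants: 19 α-ketol
Product: 20 silyl ether (as 19 with 8α-OSiEt3)
Conditions: Et3SiOTf, 2,6-lutidine, CH2Cl2, 0 °C
Reagents that add atoms: triethylsilyl trifluoromethanesulfonate, CC[Si](CC)(CC)OS(=O)(=O)C(F)(F)F
Why: Silyl triflate silylation of the hindered tertiary alcohol; the ketone has no α-hydrogen on either side, so no silyl enol ether can form. The silyl ether keeps the C8 oxygen out of the thioacylation in step 14 and out of hemiketal formation with the C13 ketone later.

Step 13
Reactants: 20 silyl ether
Product: 21 alcohol (as 20 with 9α-OH and 9β-H)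
Conditions: NaBH4, CeCl3·7H2O, MeOH, 0 °C → rt
Reagents that add atoms: none
Why: Luche-type borohydride reduction of the hindered ketone; the slightly acidic medium suppresses silyl migration to the new alkoxide and the neopentyl ester is not touched. Hydride should enter from the open β face, but the configuration at C9 is of no consequence because C9 becomes a radical in step 15.

Step 14
Reactants: 21 alcohol
Product: 22 thiocarbonyl imidazolide (O-C9 1H-imidazole-1-carbothioate of 21)
Conditions: 1,1'-thiocarbonyldiimidazole, DMAP (cat.), PhMe, 100 °C
Reagents that add atoms: 1,1'-thiocarbonyldiimidazole, S=C(n1ccnc1)n1ccnc1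
Why: Thioacylation of the secondary alcohol under neutral conditions (no alkoxide, hence no silyl migration) gives the radical precursor, the activation used in Barton–McCombie chemistry.

Step 15
Reactants: 22 thiocarbonyl imidazolide; 23 methyl vinyl ketone
Product: 24 methyl ketone (cis-decalin; 9β-(3-oxobutyl); 9α-H; 8α-OSiEt3; 8β-CH3; 4β-CH3; 4α-CO2Me; 5β-H; 10β-CH3)
Conditions: Bu3SnH (slow addition), AIBN (cat.), 23 (excess), PhMe, 90 °C
Reagents that add atoms: none
Why: A radical chain of the Barton–McCombie type turns the thiocarbonyl derivative into the secondary C9 radical, which adds to the terminal carbon of the enone (Giese reaction) and is then reduced by the stannane; a radical tolerates the two fully substituted neighbours that rule out ionic substitution at C9. The α face of C9 is the concave face next to the ring fusion, covered by C1 and the silyloxy group in one chair of ring B and by C4 in the other, so the acceptor should come from β and leave H-9 on the α face, as in the target.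

Step 16
Reactants: 24 methyl ketone
Product: 26 enol triflate (as 24 with CH2=C(OSO2CF3)– in place of the acetyl group), via lithium enolate 25 (not isolated)
Conditions: LiN(iPr)2, THF, −78 °C; then N-(5-chloropyridin-2-yl)bis(trifluoromethanesulfonimide), −78 → −20 °C
Reagents that add atoms: N-(5-chloropyridin-2-yl)bis(trifluoromethanesulfonimide), O=S(=O)(N(c1ccc(Cl)cn1)S(=O)(=O)C(F)(F)F)C(F)(F)F
Why: Kinetic deprotonation of the methyl ketone at the methyl group by the hindered amide base and O-triflation of the terminal enolate; the C4 ester has no α-hydrogen and the tertiary oxygen is silylated.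

Step 17
Reactants: 26 enol triflate; 27 tributyl(vinyl)stannane
Product: 28 diene ester (as 24 with 9β-(3-methylenepent-4-en-1-yl))
Conditions: Pd(PPh3)4 (cat.), LiCl, THF, 65 °C
Reagents that add atoms: none
Why: Stille coupling of the enol triflate with the vinylstannane forms C13–C14 and with it the 2-substituted 1,3-diene under neutral conditions.

Step 18
Reactants: 28 diene ester
Product: 29 alcohol (as 28 with 4α-CH2OH)
Conditions: LiAlH4, THF, 0 → 40 °C
Reagents that add atoms: none
Why: Hydride reduction of the neopentyl methyl ester to the C19 primary alcohol; the diene and the silyl ether are inert to LiAlH4.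

Step 19
Reactants: 29 alcohol
Product: 30 diol (as 29 with free 8α-OH)
Conditions: Bu4NF, THF, rt → 50 °C
Reagents that add atoms: none
Why: Fluoride cleavage of the tertiary silyl ether, done before the base- and light-sensitive Z-ester is present.

Step 20
Reactants: 30 diol; 31 (Z)-3-iodoacrylic acid
Product: 32 iodoacrylate (C19 (Z)-3-iodoprop-2-enoate of 30)
Conditions: DCC, DMAP (cat.), CH2Cl2, 0 °C, dark
Reagents that add atoms: none
Why: Steglich esterification; only the primary C19 hydroxyl reacts because the tertiary C8 hydroxyl is too hindered, and low temperature with catalytic DMAP keeps the Z-iodoacrylate from isomerising.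

Step 21
Reactants: 32 iodoacrylate; 33 4-hydroxyphenylboronic acid
Product: 34 target (C19 (Z)-3-(4-hydroxyphenyl)prop-2-enoate of 30)
Conditions: Pd(PPh3)4 (cat.), K3PO4, THF/H2O, rt, dark
Reagents that add atoms: none
Why: Suzuki–Miyaura coupling of the (Z)-alkenyl iodide with the arylboronic acid proceeds with retention of alkene geometry and tolerates the free phenol, the diene and the tertiary alcohol, so nothing has to be deprotected after the Z-cinnamate exists.

## Compound list

1 | methyl 4-hydroxy-3-methylbenzoate | COC(=O)c1ccc(O)c(C)c1 | starting material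
2 | methyl 3-bromo-4-hydroxy-5-methylbenzoate | COC(=O)c1cc(C)c(O)c(Br)c1 | intermediate
3 | methyl 3-bromo-4-methoxy-5-methylbenzoate | COC(=O)c1cc(C)c(OC)c(Br)c1 | intermediate
4 | methyl 4-methoxy-3-methyl-5-(4,4,5,5-tetramethyl-1,3,2-dioxaborolan-2-yl)benzoate (pinacol boronate) | COC(=O)c1cc(C)c(OC)c(B2OC(C)(C)C(C)(C)O2)c1 | intermediate
5 | methyl 3-hydroxy-4-methoxy-5-methylbenzoate | COC(=O)c1cc(C)c(OC)c(O)c1 | intermediate
6 | phenyl vinyl sulfone | C=CS(=O)(=O)c1ccccc1 | starting material
7 | methyl 4,4-dimethoxy-5-methyl-3-oxocyclohexa-1,5-diene-1-carboxylate (dienone ketal) | COC(=O)C1=CC(=O)C(OC)(OC)C(C)=C1 | intermediate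
8 | racemic methyl 5,5-dimethoxy-4-methyl-6-oxo-7-(phenylsulfonyl)bicyclo[2.2.2]oct-2-ene-2-carboxylate, sulfonyl syn to the alkene bridge (both enantiomers shown) | O=C1C(OC)(OC)[C@]2(C)C=C(C(=O)OC)[C@H]1[C@@H](S(=O)(=O)c1ccccc1)C2.O=C1C(OC)(OC)[C@@]2(C)C=C(C(=O)OC)[C@@H]1[C@H](S(=O)(=O)c1ccccc1)C2 | intermediate
9 | the enantiomer of 8 in which the bridges C4=C5, C8–C9 and C2–C1 follow clockwise when viewed from C3 towards C10 | O=C1C(OC)(OC)[C@]2(C)C=C(C(=O)OC)[C@H]1[C@@H](S(=O)(=O)c1ccccc1)C2 | intermediate
10 | vinylmagnesium bromide | C=C[Mg]Br | starting material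
11 | methyl 6-hydroxy-5,5-dimethoxy-4-methyl-7-(phenylsulfonyl)-6-vinylbicyclo[2.2.2]oct-2-ene-2-carboxylate, vinyl and sulfonyl both syn to the alkene bridge | C=C[C@]1(O)C(OC)(OC)[C@]2(C)C=C(C(=O)OC)[C@H]1[C@@H](S(=O)(=O)c1ccccc1)C2 | intermediate
12 | potassium alkoxide of 11 | C=C[C@]1([O-])C(OC)(OC)[C@]2(C)C=C(C(=O)OC)[C@H]1[C@@H](S(=O)(=O)c1ccccc1)C2.[K+] | intermediate
13 | potassium C7=C8 enolate of 14 | COC1(OC)[C@@]2(C)C[C@H](S(=O)(=O)c3ccccc3)C=C(C(=O)OC)[C@H]2CC=C1[O-].[K+] | intermediate
14 | methyl 5,5-dimethoxy-4a-methyl-6-oxo-3-(phenylsulfonyl)-3,4,4a,5,6,7,8,8a-octahydronaphthalene-1-carboxylate, cis-fused (C8 ketone, C9 ketal, C3=C4, 2β-sulfonyl, 5β-H, 10β-CH3) | COC1(OC)[C@@]2(C)C[C@H](S(=O)(=O)c3ccccc3)C=C(C(=O)OC)[C@H]2CCC1=O | intermediate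
15 | carbinol: as 14 with 8β-CH3 and 8α-OH | COC1(OC)[C@@]2(C)C[C@H](S(=O)(=O)c3ccccc3)C=C(C(=O)OC)[C@H]2CC[C@@]1(C)O | intermediate
16 | lithium dienolate (C2=C3–C4=C(OMe)OLi) from 15 | COC1(OC)[C@@]2(C)CC=CC(=C(OC)[O-])[C@H]2CC[C@@]1(C)O.[Li+] | intermediate
17 | methyl ester: cis-decalin, C2=C3, 4β-CH3, 4α-CO2Me, 5β-H, 8α-OH, 8β-CH3, C9 dimethyl ketal, 10β-CH3 | COC1(OC)[C@@]2(C)CC=C[C@@](C)(C(=O)OC)[C@H]2CC[C@@]1(C)O | intermediate
18 | saturated ester: as 17 with C2–C3 single bond | COC1(OC)[C@@]2(C)CCC[C@@](C)(C(=O)OC)[C@H]2CC[C@@]1(C)O | intermediate
19 | α-ketol: as 18 with C9 ketone | O=C1[C@@]2(C)CCC[C@@](C)(C(=O)OC)[C@H]2CC[C@@]1(C)O | intermediate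
20 | silyl ether: as 19 with 8α-OSiEt3 | O=C1[C@@]2(C)CCC[C@@](C)(C(=O)OC)[C@H]2CC[C@@]1(C)O[Si](CC)(CC)CC | intermediate
21 | alcohol: as 20 with 9α-OH, 9β-H | O[C@H]1[C@@]2(C)CCC[C@@](C)(C(=O)OC)[C@H]2CC[C@@]1(C)O[Si](CC)(CC)CC | intermediate
22 | O-(C9) 1H-imidazole-1-carbothioate of 21 | S=C(O[C@H]1[C@@]2(C)CCC[C@@](C)(C(=O)OC)[C@H]2CC[C@@]1(C)O[Si](CC)(CC)CC)n1ccnc1 | intermediate
23 | methyl vinyl ketone (but-3-en-2-one) | C=CC(C)=O | starting material
24 | methyl ketone: cis-decalin, 9β-(3-oxobutyl), 9α-H, 8α-OSiEt3, 8β-CH3, 4β-CH3, 4α-CO2Me, 5β-H, 10β-CH3 | CC(=O)CC[C@@H]1[C@@]2(C)CCC[C@@](C)(C(=O)OC)[C@H]2CC[C@@]1(C)O[Si](CC)(CC)CC | intermediate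
25 | terminal lithium enolate of 24 | [Li+].[O-]C(=C)CC[C@@H]1[C@@]2(C)CCC[C@@](C)(C(=O)OC)[C@H]2CC[C@@]1(C)O[Si](CC)(CC)CC | intermediate
26 | enol triflate: as 24 with CH2=C(OSO2CF3)– in place of acetyl | C=C(OS(=O)(=O)C(F)(F)F)CC[C@@H]1[C@@]2(C)CCC[C@@](C)(C(=O)OC)[C@H]2CC[C@@]1(C)O[Si](CC)(CC)CC | intermediate
27 | tributyl(vinyl)stannane | C=C[Sn](CCCC)(CCCC)CCCC | starting material
28 | diene ester: as 24 with 9β-(3-methylenepent-4-en-1-yl) | C=CC(=C)CC[C@@H]1[C@@]2(C)CCC[C@@](C)(C(=O)OC)[C@H]2CC[C@@]1(C)O[Si](CC)(CC)CC | intermediate
29 | alcohol: as 28 with 4α-CH2OH | C=CC(=C)CC[C@@H]1[C@@]2(C)CCC[C@@](C)(CO)[C@H]2CC[C@@]1(C)O[Si](CC)(CC)CC | intermediate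
30 | diol: as 29 with free 8α-OH | C=CC(=C)CC[C@@H]1[C@@]2(C)CCC[C@@](C)(CO)[C@H]2CC[C@@]1(C)O | intermediate
31 | (Z)-3-iodoacrylic acid | OC(=O)/C=C\I | starting material
32 | C19 (Z)-3-iodoprop-2-enoate of 30 | C=CC(=C)CC[C@@H]1[C@@]2(C)CCC[C@@](C)(COC(=O)/C=C\I)[C@H]2CC[C@@]1(C)O | intermediate
33 | 4-hydroxyphenylboronic acid | OB(O)c1ccc(O)cc1 | starting material
34 | C19 (Z)-3-(4-hydroxyphenyl)prop-2-enoate of 30 (CNP0197278.5) | C=CC(=C)CC[C@@H]1[C@@]2(C)CCC[C@@](C)(COC(=O)/C=C\c3ccc(O)cc3)[C@H]2CC[C@@]1(C)O | target

## Step count and least certain steps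

Total step count: 21. Longest linear sequence: 21 steps from 1; all coupling partners (6, 10, 23, 27, 31, 33) are commercial. Step 5 discards half of the material by design.

**Step 7 (key step).** Most likely to go wrong: base-induced side reactions of the acidic allylic sulfone that forms as the rearrangement proceeds (loss of sulfinate from the rearranged anion, or fragmentation), because product and base share the flask. Fallback: a neutral thermal oxy-Cope rearrangement. From 11, silylation with 1-(trimethylsilyl)imidazole gives the trimethylsilyl ether F1. Thermolysis in o-dichlorobenzene at about 200 °C gives, by the same [3,3] shift, the silyl enol ether F2. Mild aqueous acid then returns to the route at 14.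

**Step 9.** Most likely to go wrong: methyl delivery to the α face in more than a minor share, because the β face carries the C10 methyl group 1,3 to C4. Fallback: exchange of roles at C4, so that the entering electrophile becomes C19 and the ester becomes C18.
- From 15, dienolate 16 is formed as in step 9 and alkylated with benzyl chloromethyl ether to give the benzyloxymethyl ester F3 (4α-CH2OBn, 4β-CO2Me).
- LiAlH4 gives the alcohol F4, and Dess–Martin oxidation the aldehyde F5.
- Wolff–Kishner reduction (N2H4, KOH, diethylene glycol, 200 °C) gives the benzyl ether F6 with the 4β-methyl group.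
- H2 over Pd(OH)2/C removes the benzyl group and saturates C2=C3 to give the alcohol F7.
- Oxidation (TEMPO/PhI(OAc)2, then NaClO2) gives the acid F8, and Me3SiCHN2 returns to the route at 18.

**Step 15.** Most likely to go wrong: hydrogen transfer to the C9 radical before it adds (plain deoxygenation), since the radical is flanked by two fully substituted carbons, or an unexpected share of attack from the α face. Fallback: the chain is built through an alkene and C9 is set by hydroxyl-directed hydrogenation.
- From 20, vinylmagnesium bromide with CeCl3 gives the vinyl carbinol F9.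
- Johnson–Claisen rearrangement (MeC(OEt)3, EtCO2H cat., 140 °C) gives the ethyl ester F10 with a C9=C11 double bond.
- Bu4NF gives the allylic alcohol F11.
- H2 with [Ir(cod)(PCy3)(py)]PF6 in CH2Cl2 delivers hydrogen to C9 from the face of the 8α-hydroxyl and gives the saturated ester F12.
- iBu2AlH at −78 °C reduces the unhindered ethyl ester to the aldehyde F13.
- Dimethylmethyleneammonium iodide with Et3N gives the α-methylene aldehyde F14, and Ph3P=CH2 the diene hydroxy ester F15.
- LiAlH4 returns to the route at 30.

**Step 8.** Most likely to go wrong: attack of the methyl nucleophile from the α face if the chair of ring B with the C10 methyl group axial is populated, which would give the C8 epimer. Fallback: oxygen, not carbon, is delivered from that face. From 14, Ph3P=CH2 (excess) gives the methylene compound F16, and mCPBA the spiro-epoxide F17 with oxygen on the α face. F17 is then submitted to the conditions of step 9, in which the dissolving metal opens the epoxide at its primary carbon to the tertiary alkoxide while it forms the dienolate. Methylation returns to the route at 17.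

**Step 4.** Most likely to go wrong: dimerisation or decomposition of dienone ketal 7 before the cycloaddition, since diene and dienophile are both electron-poor. Fallback: an electron-rich partner and later oxidation. From 5, the same oxidation in the presence of phenyl vinyl sulfide gives the sulfide cycloadduct F18. Oxidation at sulfur (KHSO5, aq. MeOH) returns to the route at 8.

**Step 21.** Most likely to go wrong: Z to E isomerisation of the acrylate or of the product under palladium and base. Fallback: a Z-selective olefination. From 30, esterification with (diphenoxyphosphoryl)acetic acid (DCC) gives the phosphonoacetate F19. Horner–Wadsworth–Emmons reaction with 4-(tert-butyldimethylsilyloxy)benzaldehyde (NaI, DBU, THF, −78 → 0 °C) gives the silylated Z-cinnamate F20. HF·pyridine returns to the route at 34.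

## Further compounds

F1 | step 7 | trimethylsilyl ether of 11 | C=C[C@]1(O[Si](C)(C)C)C(OC)(OC)[C@]2(C)C=C(C(=O)OC)[C@H]1[C@@H](S(=O)(=O)c1ccccc1)C2
F2 | step 7 | C7=C8 trimethylsilyl enol ether of 14 | COC1(OC)[C@@]2(C)C[C@H](S(=O)(=O)c3ccccc3)C=C(C(=O)OC)[C@H]2CC=C1O[Si](C)(C)C
F3 | step 9 | benzyloxymethyl ester: as 17 but 4α-CH2OBn and 4β-CO2Me | COC1(OC)[C@@]2(C)CC=C[C@](COCc3ccccc3)(C(=O)OC)[C@H]2CC[C@@]1(C)O
F4 | step 9 | alcohol: as F3 with 4β-CH2OH | COC1(OC)[C@@]2(C)CC=C[C@](COCc3ccccc3)(CO)[C@H]2CC[C@@]1(C)O
F5 | step 9 | aldehyde: as F3 with 4β-CHO | COC1(OC)[C@@]2(C)CC=C[C@](COCc3ccccc3)(C=O)[C@H]2CC[C@@]1(C)O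
F6 | step 9 | benzyl ether: 4α-CH2OBn, 4β-CH3, C2=C3 | COC1(OC)[C@@]2(C)CC=C[C@](COCc3ccccc3)(C)[C@H]2CC[C@@]1(C)O
F7 | step 9 | alcohol: as 18 with 4α-CH2OH | COC1(OC)[C@@]2(C)CCC[C@@](C)(CO)[C@H]2CC[C@@]1(C)O
F8 | step 9 | acid: as 18 with 4α-CO2H | COC1(OC)[C@@]2(C)CCC[C@@](C)(C(=O)O)[C@H]2CC[C@@]1(C)O
F9 | step 15 | vinyl carbinol: as 20 with 9β-vinyl and 9α-OH | C=C[C@]1(O)[C@@]2(C)CCC[C@@](C)(C(=O)OC)[C@H]2CC[C@@]1(C)O[Si](CC)(CC)CC
F10 | step 15 | ethyl ester with C9=C11 (geometry open), 8α-OSiEt3 | CCOC(=O)CCC=C1[C@@]2(C)CCC[C@@](C)(C(=O)OC)[C@H]2CC[C@@]1(C)O[Si](CC)(CC)CC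
F11 | step 15 | allylic alcohol: as F10 with free 8α-OH | CCOC(=O)CCC=C1[C@@]2(C)CCC[C@@](C)(C(=O)OC)[C@H]2CC[C@@]1(C)O
F12 | step 15 | saturated ethyl ester, 9α-H, 8α-OH | CCOC(=O)CCC[C@@H]1[C@@]2(C)CCC[C@@](C)(C(=O)OC)[C@H]2CC[C@@]1(C)O
F13 | step 15 | C14 aldehyde | O=CCCC[C@@H]1[C@@]2(C)CCC[C@@](C)(C(=O)OC)[C@H]2CC[C@@]1(C)O
F14 | step 15 | α-methylene aldehyde | O=CC(=C)CC[C@@H]1[C@@]2(C)CCC[C@@](C)(C(=O)OC)[C@H]2CC[C@@]1(C)O
F15 | step 15 | diene hydroxy ester: as 28 with free 8α-OH | C=CC(=C)CC[C@@H]1[C@@]2(C)CCC[C@@](C)(C(=O)OC)[C@H]2CC[C@@]1(C)O
F16 | step 8 | C8 methylene compound from 14 | COC1(OC)[C@@]2(C)C[C@H](S(=O)(=O)c3ccccc3)C=C(C(=O)OC)[C@H]2CCC1=C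
F17 | step 8 | C8 spiro-epoxide, oxygen α | COC1(OC)[C@@]2(C)C[C@H](S(=O)(=O)c3ccccc3)C=C(C(=O)OC)[C@H]2CC[C@]14CO4
F18 | step 4 | racemic sulfide cycloadduct: as 8 with phenylthio on C2 (both enantiomers shown) | O=C1C(OC)(OC)[C@]2(C)C=C(C(=O)OC)[C@H]1[C@@H](Sc1ccccc1)C2.O=C1C(OC)(OC)[C@@]2(C)C=C(C(=O)OC)[C@@H]1[C@H](Sc1ccccc1)C2
F19 | step 21 | C19 (diphenoxyphosphoryl)acetate of 30 | C=CC(=C)CC[C@@H]1[C@@]2(C)CCC[C@@](C)(COC(=O)CP(=O)(Oc3ccccc3)Oc3ccccc3)[C@H]2CC[C@@]1(C)O
F20 | step 21 | tert-butyldimethylsilyl ether of 34 at the phenol | C=CC(=C)CC[C@@H]1[C@@]2(C)CCC[C@@](C)(COC(=O)/C=C\c3ccc(O[Si](C)(C)C(C)(C)C)cc3)[C@H]2CC[C@@]1(C)O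
A1 | alternative 1 | 2-methyl-5-(1-methyl-4-oxocyclohexa-2,5-dien-1-yl)pentanal (racemic) | O=CC(C)CCCC1(C)C=CC(=O)C=C1
A2 | alternative 1 | cis-fused 1,4a-dimethyl-7-oxo-1,2,3,4,4a,7,8,8a-octahydronaphthalene-1-carbaldehyde | O=C1C=C[C@@]2(C)CCC[C@@](C)(C=O)[C@H]2C1
A3 | alternative 2 | methyl (2Z)-5-{2-[(4E)-1-(benzyloxy)-4-methylhepta-4,6-dien-3-yl]-1,3-dioxolan-2-yl}-2-methylpent-2-enoate | c1ccccc1COCC[C@H](/C(C)=C/C=C)C1(CC/C=C(/C)C(=O)OC)OCCO1
A4 | alternative 2 | cis-fused octalin methyl ester with C8 dioxolane, C1=C2 and 9-(2-benzyloxyethyl) | c1ccccc1COCC[C@@H]1[C@@]2(C)C=CC[C@@](C)(C(=O)OC)[C@H]2CCC13OCCO3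
A5 | alternative 3 | 2,6-dimethyl-1,4-benzoquinone | CC1=CC(=O)C=C(C)C1=O
A6 | alternative 3 | (E)-tert-butyldimethyl[(2-methylpenta-2,4-dien-1-yl)oxy]silane | C=C/C=C(\C)CO[Si](C)(C)C(C)(C)C
A7 | alternative 3 | cis-fused 2,5,8a-trimethyl-5-(tert-butyldimethylsilyloxymethyl)-4a,5,8,8a-tetrahydronaphthalene-1,4-dione | O=C1[C@@]2(C)CC=C[C@@](C)(CO[Si](C)(C)C(C)(C)C)[C@H]2C(=O)C=C1C
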